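Ring A of the target carries its C3 oxygen para to the quaternary carbon C10. Ring A therefore maps onto an achiral 4,4-disubstituted cyclohexa-2,5-dienone whose mirror plane passes through C3 and C10. The route rests on cutting C5–C6 in ring B. The pendant methyl ketone of this dienone condenses with a chiral primary-amine salt to give the terminal enamine, and this carbon nucleophile adds to only one of the two mirror-related β-carbons. That single operation forms C5–C6, closes ring B, fixes C10 absolutely, and leaves a C3 enone and a C7 ketone that are easily told apart. C7, C3 and C5 are later set relative to C10 by equilibration, hydride delivery with Mitsunobu inversion, and a Schenck ene reaction.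

Key step: step 6

Numbering remark: eudesmane numbering is used for all bicyclic compounds. Ring A is C1–C5 and C10; ring B is C5–C10; C14 is the methyl on C10; C15 is the carbon on C4; C11–C13 are the side chain on C7. β denotes the face that carries C14.

Assumption: the quinine-derived amine is taken to give the bicyclic enedione as drawn; if it gives the mirror image, the pseudo-enantiomeric quinidine-derived amine is used instead.

Step 1
Reactants: 1 3-ethoxycyclohex-2-en-1-one; 2 2-(2-bromoethyl)-2-methyl-1,3-dioxolane
Product: 3 rac-3-ethoxy-6-[2-(2-methyl-1,3-dioxolan-2-yl)ethyl]cyclohex-2-en-1-one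
Conditions: LiN(i-Pr)2, THF, −78 °C; then 2, DMPU, −78 °C → rt
Reagents that add atoms: none
Why: Stork–Danheiser α′-alkylation, in which the vinylogous ester is deprotonated kinetically at C6 and the sluggish primary bromide is used first, while the enolate carbon is still unhindered; the new stereocentre is racemic and irrelevant.

Step 2
Reactants: 3 rac-3-ethoxy-6-[2-(2-methyl-1,3-dioxolan-2-yl)ethyl]cyclohex-2-en-1-one; 4 iodomethane
Product: 5 rac-3-ethoxy-6-methyl-6-[2-(2-methyl-1,3-dioxolan-2-yl)ethyl]cyclohex-2-en-1-one
Conditions: LiN(i-Pr)2, THF, −78 °C; then MeI, −78 → 0 °C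
Reagents that add atoms: none
Why: Second Stork–Danheiser α′-alkylation, which closes the quaternary carbon (future C10) with the smallest and most reactive electrophile; the racemate is harmless because chirality is erased in step 4.

Step 3
Reactants: 5 rac-3-ethoxy-6-methyl-6-[2-(2-methyl-1,3-dioxolan-2-yl)ethyl]cyclohex-2-en-1-one
Product: 7 rac-4-methyl-4-[2-(2-methyl-1,3-dioxolan-2-yl)ethyl]cyclohex-2-en-1-one, via ethoxy allylic alcohol 6 (not isolated)
Conditions: LiAlH4, Et2O, 0 °C; then 0.5 M aq. HCl, THF, 0 °C
Reagents that add atoms: water, O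
Why: Stork–Danheiser carbonyl transposition, in which 1,2-hydride addition gives the very acid-labile alcohol 6, and this ionises and hydrolyses under acid far milder than the dioxolane needs, so the side-chain ketone stays masked.

Step 4
Reactants: 7 rac-4-methyl-4-[2-(2-methyl-1,3-dioxolan-2-yl)ethyl]cyclohex-2-en-1-one
Product: 8 4-methyl-4-[2-(2-methyl-1,3-dioxolan-2-yl)ethyl]cyclohexa-2,5-dien-1-one (achiral)
Conditions: LiN(i-Pr)2, THF, −78 °C; then PhS(Cl)=N-t-Bu, −78 °C
Reagents that add atoms: none
Why: Mukaiyama dehydrogenation, in which the quaternary γ-carbon leaves only the cross-conjugated α′-enolate available and its sulfur adduct eliminates in a syn fashion at low temperature; both enantiomers of 7 converge on one achiral dienone.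

Step 5
Reactants: 8 4-methyl-4-[2-(2-methyl-1,3-dioxolan-2-yl)ethyl]cyclohexa-2,5-dien-1-one
Product: 9 4-methyl-4-(3-oxobutyl)cyclohexa-2,5-dien-1-one (achiral, prochiral)
Conditions: PPTS (cat.), acetone/H2O, 40 °C
Reagents that add atoms: water, O
Why: Acid-catalysed acetal hydrolysis under conditions too mild for dienone–phenol rearrangement or acid-promoted racemic cyclisation, so the nucleophilic ketone is unmasked only just before the asymmetric step.

Step 6
Reactants: 9 4-methyl-4-(3-oxobutyl)cyclohexa-2,5-dien-1-one
Product: 10 (5R,10R)-10-methyl-cis-octal-1-ene-3,7-dione (5β-H, 10β-CH3)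
Conditions: 9-amino-9-deoxy-epi-quinine (20 mol %), CF3CO2H (40 mol %), toluene, rt
Reagents that add atoms: none
Why: The primary amine condenses with the unhindered side-chain ketone, the iminium ion tautomerises to the terminal enamine C6=C7, C6 adds to the β-carbon C5 of one enone arm, and hydrolysis of the product iminium ion releases 10 and the catalyst. The closest known reaction type is the amine-catalysed desymmetrising intramolecular Michael addition to 4,4-disubstituted cyclohexadienones, run here with a cinchona primary amine because such amines, unlike secondary ones, engage methyl ketones through their CH3 carbon. Ring B closes in the 6-(enolendo)-exo-trig mode, with the attacked C4=C5 bond outside and the enamine C6=C7 bond inside the new ring. C5 is controlled by the three-atom tether, which reaches the planar dienone only on the face where C9 stands, so H5 and the C10 methyl become cis; C10 is controlled by the catalyst alone, whose protonated quinuclidine is expected to hydrogen-bond the C3 carbonyl and so present one of the two enantiotopic arms to the enamine. The step needs regioselectivity between the two possible enamines, and the substrate secures it: the internal enamine carbon C8 could only close a four-membered ring, and the cross-conjugated C3 carbonyl is too deactivated to compete for the amine. Racemic background reaction is limited by the late unmasking in step 5 and by an apolar solvent at ambient temperature.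

Step 7
Reactants: 10 (5R,10R)-10-methyl-cis-octal-1-ene-3,7-dione
Product: 11 7,7-ethylenedioxy-10β-methyl-5βH-octal-1-en-3-one
Conditions: TMSOCH2CH2OTMS, TMSOTf (cat.), CH2Cl2, −78 °C; pyridine quench
Reagents that add atoms: 1,2-bis(trimethylsilyloxy)ethane, C[Si](C)(C)OCCO[Si](C)(C)C
Why: Noyori acetalisation, which at −78 °C acetalises a saturated ketone far faster than a conjugated enone; masking C7 also shuts off the retro-Michael path of the C3/C7 1,5-diketone that could racemise 10 under base.

Step 8
Reactants: 11 7,7-ethylenedioxy-10β-methyl-5βH-octal-1-en-3-one; 4 iodomethane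
Product: 12 7,7-ethylenedioxy-4,10β-dimethyl-5βH-octal-1-en-3-one (C4 epimers)
Conditions: LiN(i-Pr)2, THF, −78 °C; then MeI, −78 → −20 °C
Reagents that add atoms: none
Why: Kinetic enolate alkylation, which installs C15 regiospecifically because C10 is quaternary and C2 is vinylic, leaving only the hydrogens at C4 acidic; the C4 configuration does not matter because C4 becomes sp2 in step 11.

Step 9
Reactants: 12 7,7-ethylenedioxy-4,10β-dimethyl-5βH-octal-1-en-3-one
Product: 14 3-hydroxy-4,10β-dimethyl-5βH-octal-1-en-7-one (C3/C4 epimers), via allylic alcohol ketal 13 (not isolated)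
Conditions: NaBH4, CeCl3·7H2O, MeOH, −20 °C; then 1 M aq. HCl, THF, rt
Reagents that add atoms: water, O
Why: Luche 1,2-reduction followed by acetal hydrolysis in the same flask, which temporarily removes the enone (a Michael acceptor for TosMIC anion and, with C7=O, a retro-Michael-prone 1,5-diketone) and frees C7 while C5 is still sp3, because a Δ4-7-ketone would carry a doubly activated, readily enolised C6H2 group.

Step 10
Reactants: 14 3-hydroxy-4,10β-dimethyl-5βH-octal-1-en-7-one
Product: 15 3-hydroxy-4,10β-dimethyl-5βH-octal-1-ene-7-carbonitrile (C3/C4/C7 epimers)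
Conditions: TosMIC, t-BuOK, DME/EtOH, 0 → 35 °C
Reagents that add atoms: p-toluenesulfonylmethyl isocyanide (TosMIC), Cc1ccc(cc1)S(=O)(=O)C[N+]#[C-]
Why: Van Leusen reductive cyanation, which turns the unhindered cyclohexanone into the nitrile (adding C11) and tolerates the free hydroxyl, since alcohols are co-solvents of this reaction; the C7 epimer mixture is corrected in step 16.

Step 11
Reactants: 15 3-hydroxy-4,10β-dimethyl-5βH-octal-1-ene-7-carbonitrile
Product: 17 3-oxo-12,13-dinoreudesma-1,4-diene-11-nitrile (10β-CH3; C7 epimers), via enone nitrile 16 (not isolated)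
Conditions: DDQ (2.5 equiv), 1,4-dioxane, rt → reflux
Reagents that add atoms: none
Why: DDQ allylic oxidation followed by DDQ dehydrogenation, in which the only available enol (C3=C4) loses hydride from the tertiary C5–H rather than from the primary C15–H, giving the cross-conjugated dienone and erasing C3, C4 and C5 so that all diastereomers converge.

Step 12
Reactants: 17 3-oxo-12,13-dinoreudesma-1,4-diene-11-nitrile
Product: 18 3-oxo-12,13-dinoreudesm-4-ene-11-nitrile (10β-CH3; C7 epimers)
Conditions: H2 (1 atm), RhCl(PPh3)3 (5 mol %), toluene/EtOH, rt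
Reagents that add atoms: none
Why: Chemoselective homogeneous hydrogenation, in which RhCl(PPh3)3 saturates the disubstituted C1=C2 bond and leaves the tetrasubstituted C4=C5 bond and the nitrile untouched, the established selectivity for 1,4-dien-3-ones of the santonin and steroid type.

Step 13
Reactants: 18 3-oxo-12,13-dinoreudesm-4-ene-11-nitrile
Product: 19 3β-hydroxy-12,13-dinoreudesm-4-ene-11-nitrile (C7 epimers)
Conditions: NaBH4, CeCl3·7H2O, MeOH, −40 → 0 °C
Reagents that add atoms: none
Why: Luche reduction, in which hydride adds 1,2 along the axial trajectory on the α face of the half-chair ring A and gives the pseudo-equatorial 3β-alcohol, as for steroidal and eudesmane 4-en-3-ones.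

Step 14
Reactants: 19 3β-hydroxy-12,13-dinoreudesm-4-ene-11-nitrile
Product: 20 3β-(tert-butyldimethylsilyloxy)-12,13-dinoreudesm-4-ene-11-nitrile (C7 epimers)
Conditions: TBSCl, imidazole, DMF, rt
Reagents that add atoms: tert-butyldimethylsilyl chloride, CC(C)(C)[Si](C)(C)Cl
Why: Silyl ether protection, which shields the allylic alcohol from the Grignard, amide-base and palladium steps that follow.

Step 15
Reactants: 20 3β-(tert-butyldimethylsilyloxy)-12,13-dinoreudesm-4-ene-11-nitrile
Product: 22 7-acetyl-3β-(tert-butyldimethylsilyloxy)-4,10β-dimethyl-Δ4-octalin (C7 epimers), via N-H ketimine 21 (not isolated)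
Conditions: MeMgBr, Et2O/toluene, 60 °C; then 10 % aq. AcOH, 0 °C → rt
Reagents that add atoms: methylmagnesium bromide, C[Mg]Br; water, O
Why: Grignard addition to a nitrile, which stops at the magnesium ketimine; mild acidic work-up then hydrolyses this to the methyl ketone (adding C13) without harming the silyl ether.

Step 16
Reactants: 22 7-acetyl-3β-(tert-butyldimethylsilyloxy)-4,10β-dimethyl-Δ4-octalin (C7 epimers)
Product: 23 7β-acetyl-3β-(tert-butyldimethylsilyloxy)-4,10β-dimethyl-Δ4-octalin (7α-H)
Conditions: NaOMe (0.3 equiv), MeOH, 40 °C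
Reagents that add atoms: none
Why: Thermodynamic epimerisation via the enolate, which should favour the equatorial 7β-acetyl group because ring B of the Δ4-octalin is a locked chair with the C10 methyl axial; the separable 7α-epimer can be resubmitted, and the isolated C4=C5 bond cannot migrate.

Step 17
Reactants: 23 7β-acetyl-3β-(tert-butyldimethylsilyloxy)-4,10β-dimethyl-Δ4-octalin
Product: 24 1-[3β-(tert-butyldimethylsilyloxy)-4,10β-dimethyl-Δ4-octalin-7β-yl]ethenyl trifluoromethanesulfonate
Conditions: LiN(i-Pr)2, THF, −78 °C; then PhNTf2, −78 → 0 °C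
Reagents that add atoms: N-phenylbis(trifluoromethanesulfonimide), O=S(=O)(C(F)(F)F)N(c1ccccc1)S(=O)(=O)C(F)(F)F
Why: Kinetic enol triflate formation, in which the hindered amide base removes a proton from the methyl group rather than the tertiary C7–H, so O-triflation gives the terminal vinyl triflate with C7 untouched.

Step 18
Reactants: 24 1-[3β-(tert-butyldimethylsilyloxy)-4,10β-dimethyl-Δ4-octalin-7β-yl]ethenyl trifluoromethanesulfonate
Product: 25 methyl 3β-(tert-butyldimethylsilyloxy)eudesma-4,11(13)-dien-12-oate
Conditions: CO (1 atm), Pd(OAc)2 (5 mol %), PPh3 (10 mol %), Et3N, MeOH/DMF, 40 °C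
Reagents that add atoms: carbon monoxide, [C-]#[O+]; methanol, CO
Why: Palladium-catalysed methoxycarbonylation of a vinyl triflate (oxidative addition to zerovalent palladium, CO insertion, methanolysis), which delivers the α-substituted acrylate ester directly and adds C12 and the ester methyl.

Step 19
Reactants: 25 methyl 3β-(tert-butyldimethylsilyloxy)eudesma-4,11(13)-dien-12-oate
Product: 26 methyl 3β-hydroxyeudesma-4,11(13)-dien-12-oate
Conditions: Bu4NF, AcOH (1:1), THF, 0 °C → rt
Reagents that add atoms: none
Why: Fluoride desilylation buffered with acetic acid, which avoids both acid ionisation of the electron-rich allylic alcohol and base-induced addition to the acrylate.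

Step 20
Reactants: 26 methyl 3β-hydroxyeudesma-4,11(13)-dien-12-oate; 27 angelic acid, (Z)-2-methylbut-2-enoic acid
Product: 28 methyl 3α-angeloyloxyeudesma-4,11(13)-dien-12-oate
Conditions: PPh3, DIAD, toluene, 0 °C → rt (betaine pre-formed)
Reagents that add atoms: none
Why: Mitsunobu esterification, in which angelate displaces the equatorial 3β-oxyphosphonium group by SN2 attack along the axial α trajectory and inverts C3; the acid acts only as a carboxylate nucleophile and is never activated at its acyl carbon, so Z→E isomerisation to the tiglate is avoided.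

Step 21
Reactants: 28 methyl 3α-angeloyloxyeudesma-4,11(13)-dien-12-oate
Product: 29 methyl (3R,5S,7R,10S)-3α-angeloyloxy-5α-hydroperoxyeudesma-4(15),11(13)-dien-12-oate (CNP0137897.2)
Conditions: O2, visible light, tetraphenylporphyrin (cat.), CH2Cl2, −20 °C; no reductive work-up
Reagents that add atoms: dioxygen, O=O
Why: Schenck ene reaction, in which singlet oxygen reacts only with the electron-rich tetrasubstituted C4=C5 bond, approaches from the α face opposite the axial C10 methyl, bonds to C5 and takes hydrogen from the freely rotating C15 methyl (on that face H3 is absent, being β, and H6α is equatorial and misaligned), which sets the 5α-hydroperoxide and the C4=C15 methylene together.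

Compound list
1 | 3-ethoxycyclohex-2-en-1-one | CCOC1=CC(=O)CCC1 | starting material
2 | 2-(2-bromoethyl)-2-methyl-1,3-dioxolane | CC1(CCBr)OCCO1 | starting material
3 | rac-3-ethoxy-6-[2-(2-methyl-1,3-dioxolan-2-yl)ethyl]cyclohex-2-en-1-one | CCOC1=CC(=O)C(CCC2(C)OCCO2)CC1 | intermediate
4 | iodomethane | CI | starting material
5 | rac-3-ethoxy-6-methyl-6-[2-(2-methyl-1,3-dioxolan-2-yl)ethyl]cyclohex-2-en-1-one | CCOC1=CC(=O)C(C)(CCC2(C)OCCO2)CC1 | intermediate
6 | 3-ethoxy-6-methyl-6-[2-(2-methyl-1,3-dioxolan-2-yl)ethyl]cyclohex-2-en-1-ol (racemic diastereomer mixture) | CCOC1=CC(O)C(C)(CCC2(C)OCCO2)CC1 | intermediate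
7 | rac-4-methyl-4-[2-(2-methyl-1,3-dioxolan-2-yl)ethyl]cyclohex-2-en-1-one | CC1(CCC2(C)OCCO2)C=CC(=O)CC1 | intermediate
8 | 4-methyl-4-[2-(2-methyl-1,3-dioxolan-2-yl)ethyl]cyclohexa-2,5-dien-1-one (achiral) | CC1(CCC2(C)OCCO2)C=CC(=O)C=C1 | intermediate
9 | 4-methyl-4-(3-oxobutyl)cyclohexa-2,5-dien-1-one (achiral) | CC(=O)CCC1(C)C=CC(=O)C=C1 | intermediate
10 | (5R,10R)-10-methyl-cis-octal-1-ene-3,7-dione (5β-H, 10β-CH3) | O=C1CC[C@@]2(C)C=CC(=O)C[C@H]2C1 | intermediate
11 | 7,7-ethylenedioxy-10β-methyl-5βH-octal-1-en-3-one | C13(OCCO3)CC[C@@]2(C)C=CC(=O)C[C@H]2C1 | intermediate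
12 | 7,7-ethylenedioxy-4,10β-dimethyl-5βH-octal-1-en-3-one (C4 epimers) | C13(OCCO3)CC[C@@]2(C)C=CC(=O)C(C)[C@H]2C1 | intermediate
13 | 7,7-ethylenedioxy-4,10β-dimethyl-5βH-octal-1-en-3-ol (C3/C4 epimers) | C13(OCCO3)CC[C@@]2(C)C=CC(O)C(C)[C@H]2C1 | intermediate
14 | 3-hydroxy-4,10β-dimethyl-5βH-octal-1-en-7-one (C3/C4 epimers) | O=C1CC[C@@]2(C)C=CC(O)C(C)[C@H]2C1 | intermediate
15 | 3-hydroxy-4,10β-dimethyl-5βH-octal-1-ene-7-carbonitrile (C3/C4/C7 epimers) | N#CC1CC[C@@]2(C)C=CC(O)C(C)[C@H]2C1 | intermediate
16 | 4,10β-dimethyl-3-oxo-5βH-octal-1-ene-7-carbonitrile (C4/C7 epimers) | N#CC1CC[C@@]2(C)C=CC(=O)C(C)[C@H]2C1 | intermediate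
17 | 3-oxo-12,13-dinoreudesma-1,4-diene-11-nitrile (C7 epimers) | N#CC1CC[C@@]2(C)C=CC(=O)C(C)=C2C1 | intermediate
18 | 3-oxo-12,13-dinoreudesm-4-ene-11-nitrile (C7 epimers) | N#CC1CC[C@@]2(C)CCC(=O)C(C)=C2C1 | intermediate
19 | 3β-hydroxy-12,13-dinoreudesm-4-ene-11-nitrile (C7 epimers) | N#CC1CC[C@@]2(C)CC[C@H](O)C(C)=C2C1 | intermediate
20 | 3β-(tert-butyldimethylsilyloxy)-12,13-dinoreudesm-4-ene-11-nitrile (C7 epimers) | N#CC1CC[C@@]2(C)CC[C@H](O[Si](C)(C)C(C)(C)C)C(C)=C2C1 | intermediate
21 | N-H ketimine of 22 | CC(=N)C1CC[C@@]2(C)CC[C@H](O[Si](C)(C)C(C)(C)C)C(C)=C2C1 | intermediate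
22 | 7-acetyl-3β-(tert-butyldimethylsilyloxy)-4,10β-dimethyl-Δ4-octalin (C7 epimers) | CC(=O)C1CC[C@@]2(C)CC[C@H](O[Si](C)(C)C(C)(C)C)C(C)=C2C1 | intermediate
23 | 7β-acetyl-3β-(tert-butyldimethylsilyloxy)-4,10β-dimethyl-Δ4-octalin | CC(=O)[C@@H]1CC[C@@]2(C)CC[C@H](O[Si](C)(C)C(C)(C)C)C(C)=C2C1 | intermediate
24 | 1-[3β-(tert-butyldimethylsilyloxy)-4,10β-dimethyl-Δ4-octalin-7β-yl]ethenyl trifluoromethanesulfonate | C=C(OS(=O)(=O)C(F)(F)F)[C@@H]1CC[C@@]2(C)CC[C@H](O[Si](C)(C)C(C)(C)C)C(C)=C2C1 | intermediate
25 | methyl 3β-(tert-butyldimethylsilyloxy)eudesma-4,11(13)-dien-12-oate | C=C(C(=O)OC)[C@@H]1CC[C@@]2(C)CC[C@H](O[Si](C)(C)C(C)(C)C)C(C)=C2C1 | intermediate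
26 | methyl 3β-hydroxyeudesma-4,11(13)-dien-12-oate | C=C(C(=O)OC)[C@@H]1CC[C@@]2(C)CC[C@H](O)C(C)=C2C1 | intermediate
27 | angelic acid, (Z)-2-methylbut-2-enoic acid | C/C=C(/C)C(=O)O | starting material
28 | methyl 3α-angeloyloxyeudesma-4,11(13)-dien-12-oate | C=C(C(=O)OC)[C@@H]1CC[C@@]2(C)CC[C@@H](OC(=O)/C(C)=C\C)C(C)=C2C1 | intermediate
29 | methyl (3R,5S,7R,10S)-3α-angeloyloxy-5α-hydroperoxyeudesma-4(15),11(13)-dien-12-oate (CNP0137897.2) | C=C(C(=O)OC)[C@@H]1CC[C@@]2(C)CC[C@@H](OC(=O)/C(C)=C\C)C(=C)[C@]2(OO)C1 | target

Total step count: 21. Longest linear sequence: 21 steps (1 → 29). The route is fully linear; 2, 4 and 27 are bought.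

Steps most likely to fail

**Step 6.** Enamine formation from the methyl ketone may be slow. Reversible Michael addition or a competing uncatalysed cyclisation would then lower conversion and enantiomeric purity.
- The fallback replaces catalysis by a covalently bound auxiliary and a metallated aza-enolate, and it sets out from 9.
- Condensation of the side-chain ketone with (S)-1-amino-2-(methoxymethyl)pyrrolidine (cyclohexane, reflux, water separation) gives the SAMP hydrazone of the dienone F1.
- LiN(i-Pr)2 in THF at low temperature deprotonates the hydrazone methyl group. The lithium aza-enolate closes the same C5–C6 bond under chelation control by the auxiliary and gives the SAMP hydrazone of the bicyclic enedione F2.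
- The diastereomers of F2 can be separated, which upgrades the stereochemical purity.
- Two-phase hydrolysis with saturated aqueous oxalic acid and Et2O frees the C7 ketone and comes back to the route at 10.
- The enantiomeric auxiliary is taken if the sense of induction is wrong.

**Step 20.** Elimination towards the 2,4-diene, SN2′ attack, or ionisation with loss of stereochemical integrity may compete with clean inversion at the allylic C3. The weakly acidic angelic acid may also react sluggishly.
- The fallback sets C3 by reagent-controlled reduction and then acylates with retention; it sets out from 26.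
- MnO2 in CH2Cl2 oxidises the allylic alcohol to methyl 3-oxoeudesma-4,11(13)-dien-12-oate F3.
- Corey–Bakshi–Shibata reduction ((S)-2-methyl-CBS-oxazaborolidine, catecholborane, toluene, −78 °C, with the α-methyl-substituted alkenyl side as the large group) should give methyl 3α-hydroxyeudesma-4,11(13)-dien-12-oate F4.
- Acid 27 and 2,4,6-trichlorobenzoyl chloride with Et3N give the mixed angelic 2,4,6-trichlorobenzoic anhydride F5.
- F5 acylates F4 in warm toluene without a nucleophilic catalyst (Yamaguchi-type esterification, chosen to keep the Z geometry). The fallback comes back to the route at 28.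

**Step 21.** The pseudo-axial 3α-ester crowds the α face, so facial discrimination may be poor. Hydrogen abstraction at C6 may also compete and give the regioisomeric C4 hydroperoxide.
- The fallback changes the control element from steric bias to hydrogen-bond direction; it sets out from 26 and passes through the 3α-alcohol F4 made as above.
- Photooxygenation of F4 in an apolar medium (O2, tetraphenylporphyrin, toluene, −20 °C) should be steered to the α face by the 3α-hydroxyl. It should give methyl 3α-hydroxy-5α-hydroperoxyeudesma-4(15),11(13)-dien-12-oate F6.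
- The more acidic and more nucleophilic OOH group is silylated selectively (Et3SiCl, 1 equiv, imidazole, CH2Cl2, −40 °C) to the 5α-triethylsilylperoxy 3α-alcohol F7.
- The 3α-hydroxyl is acylated with the mixed anhydride F5 (Et3N, toluene, 40 °C) to the 5α-triethylsilylperoxy 3α-angelate F8.
- Buffered fluoride (Bu4NF/AcOH, THF, 0 °C) frees the hydroperoxide, and the fallback comes back to the route at 29.

Further compounds
F1 | step 6 | SAMP hydrazone of 4-methyl-4-(3-oxobutyl)cyclohexa-2,5-dien-1-one | C/C(CCC1(C)C=CC(=O)C=C1)=N\N1CCC[C@H]1COC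
F2 | step 6 | C7 SAMP hydrazone of (5R,10R)-10-methyl-cis-octal-1-ene-3,7-dione | COC[C@@H]1CCCN1N=C1CC[C@@]2(C)C=CC(=O)C[C@H]2C1
F3 | step 20 | methyl 3-oxoeudesma-4,11(13)-dien-12-oate | C=C(C(=O)OC)[C@@H]1CC[C@@]2(C)CCC(=O)C(C)=C2C1
F4 | step 20 | methyl 3α-hydroxyeudesma-4,11(13)-dien-12-oate | C=C(C(=O)OC)[C@@H]1CC[C@@]2(C)CC[C@@H](O)C(C)=C2C1
F5 | step 20 | angelic 2,4,6-trichlorobenzoic anhydride | C/C=C(/C)C(=O)OC(=O)c1c(Cl)cc(Cl)cc1Cl
F6 | step 21 | methyl 3α-hydroxy-5α-hydroperoxyeudesma-4(15),11(13)-dien-12-oate | C=C(C(=O)OC)[C@@H]1CC[C@@]2(C)CC[C@@H](O)C(=C)[C@]2(OO)C1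
F7 | step 21 | methyl 3α-hydroxy-5α-(triethylsilylperoxy)eudesma-4(15),11(13)-dien-12-oate | C=C(C(=O)OC)[C@@H]1CC[C@@]2(C)CC[C@@H](O)C(=C)[C@]2(OO[Si](CC)(CC)CC)C1
F8 | step 21 | methyl 3α-angeloyloxy-5α-(triethylsilylperoxy)eudesma-4(15),11(13)-dien-12-oate | C=C(C(=O)OC)[C@@H]1CC[C@@]2(C)CC[C@@H](OC(=O)/C(C)=C\C)C(=C)[C@]2(OO[Si](CC)(CC)CC)C1
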